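All runs are calculated for substances that don't exist; noise was put on by code.

A small charge is where the evidence lies: the cedar run gives target readings up to 8.00 min, and the flask asks for a doubled charge read 10.0 times later.

in all of them: gas phase 200 mM (held)
- cedar: substrate 0.75 M; run made earlier
- flask: substrate 1.5 M; time 80 min

- cedar (time / min: target / %): 0.667: 0; 1.00: 2.9; 1.33: 1.2; 2.50: 6.2; 3.00: 6.0; 5.00: 13.6; 8.00: 19.4

(each reading ± 1 percentage point)

- at the start none of the gas phase is in solution

- the target standing at 80 min, as a percentage of the substrate charged
- the change that raises the amount of target at 80 min, in percent of the substrate charged most ("none" if none brings more than 2 percentage points) (zeta / gamma / none)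
- amount of target at 80 min, in percent of the substrate charged, after gamma

- zeta: doubling the transfer coefficient of the gas phase, all else as stated
- gamma: doubling the saturation concentration of gas phase, all else as stated

**Target constant.** This reckoning supposes that c(dissolved gas) stays near 200 mM, so that target forms in a pseudo-first-order way from substrate. The target constant, the logarithm of the inverse of the share not yet turned into target, divided by the time, is then 0.0270 min⁻¹ from the last cedar reading. The reading at 5.00 min gives 0.0292 min⁻¹, which agrees within the scatter of 1 percentage point.

**Two ways.** With this constant, the flask at 80 min reaches 88.4%. The other way keeps the cedar rate of 18.2 mM min⁻¹ constant, which gives 97.0% of the larger charge, a higher figure. The second way cheats: it holds the rate read on the smaller cedar charge level up to 80 min while substrate is being used. This reckoning therefore commits to 88.4%, and to 98.7% with the saturation doubled. With c(dissolved gas) supposed near saturation, this reckoning leaves the target constant unchanged under zeta, and so it picks gamma. The cedar run has no substrate reading, so substrate is the reading to watch in a repeat.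

**The forecast.** The forecast gives 91%, somewhat above this reckoning, then gamma as best change and 99% after it, holding that “Doubling saturation doubles the driving force in both readings”.

**Flask result.** The flask stands at 7.93% of target at 80 min. Gamma gives 13.1%, a gain of 5.2 points against 1 point for zeta.

    gas phase ⇌ dissolved gas, rate k1*(csat - [dissolved gas]) (kL = 0.560 min⁻¹)
    substrate + dissolved gas ⇌ target (K = 24.0 L mol⁻¹, k = 0.400 L mol⁻¹ min⁻¹)
    substrate → side product (k = 0.0270 min⁻¹)
    target ⇌ isomer of the product (K = 11.0, k = 0.00960 min⁻¹)
    2 substrate → homo dimer (k = 0.120 L mol⁻¹ min⁻¹)

**Substrate's pace.** At 80.0 min the flask's homo dimer stands at 66.8% of the charge, two substrate counted per unit. At 8.00 min the flask's substrate stands at 17.4%, and the same logarithm gives it 0.219 min⁻¹, faster than the target constant 0.0270 min⁻¹. The target constant times the 1.32% of substrate at 80.0 min, held level over the 70.0 min up to the neighbour's reading, comes to 2.49% of new target. The neighbour flask, the same flask read at 150 min, holds less target than the 7.93% at 80 min, namely 3.65%.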